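## Assumptions

- Benzoylquinine is assumed to expose the enolate face that leads to the 3R lactone, by analogy with the face its ketene enolates offer to other electrophiles. If a model annulation shows the opposite sense, benzoylquinidine replaces it and nothing else changes.
- 4-Bromo-1,2-bis(benzyloxy)benzene (8) is taken to be a catalogue compound.
- Chain atoms are named Cα (benzylic to ring A'), Cβ (carbinol carbon) and Cγ (bonded to ring B' and to C8).

## Structural features

Gambiriin A1 is a chalcane–flavan dimer. An intact (+)-catechin unit (rings A, B and C; 2R,3S, trans) carries at C8 of ring A an open chain C8–Cγ–Cβ–Cα, in which Cγ also bears catechol ring B', Cβ bears a secondary hydroxyl and CαH2 ends in phloroglucinol ring A'. The four stereocentres form two adjacent pairs, C2/C3 in ring C and Cγ (R)/Cβ (S) in the chain. Aromatic ring A insulates the pairs from each other, so the chain diad cannot be relayed from the catechin and must be set by a reagent. The molecule has eleven free hydroxyl groups and is sensitive to air and base; the benzylic C2–O1 ether opens under strong acid, and Cγ, doubly benzylic and ortho to the C7 hydroxyl, can ionise through a quinone methide. The real difficulty is the crowded C8–Cγ(ring B')–Cβ(OH) array: a bond to C8 (not C6), a diarylmethine stereocentre and a neighbouring carbinol must be made with relative and absolute control and without a nearby stereocentre to help. The feature exploited is that Cγ is benzylic to C8 and C8 is ortho to the C7 oxygen, so O7–C7–C8–Cγ is a latent o-quinone methide (O=C7–C8=Cγ) and the Cβ–Cα pair with its Cβ oxygen is a benzyloxyketene. Their union is a six-membered lactone (O7–Cα, Cγ–Cβ) whose acyl carbon is Cα, the carbon that later accepts ring A'. A check of the descriptors shows that its cis arrangement of the Cβ oxygen and ring B' (3R,4R in the lactone) is exactly the Cβ (S)/Cγ (R) diad of the target; the change of letter at Cβ is only a change of substituent priority.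

## Logic of the disconnections

23 back to 22. The ten O–CH2Ph bonds are cut last. One kind of protecting group throughout means a single neutral final step and no free polyphenol earlier. The demand is that the last step cleaves ten ethers without touching the benzylic C2–O1 bond, and that nothing before it uses hydrogenolysis.

22 back to 21. The Cα–H bond is exchanged for Cα–OH. Cα comes from the key step as an acyl carbon, so it meets ring A' as an electrophile and must lose its oxygen afterwards; a 2,4,6-trialkoxyphenyl carbinol is the easiest benzylic alcohol to reduce. The demand is that hydride capture at Cα beats proton loss from Cβ and ring closure onto ring B' or O7.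

21 back to 16 and 19 (19 from 18, 18 from 17). The Cα–C1 bond of ring A' is cut. Ring A' is symmetrical, so its anion is one species, and the electrophile is the aldehyde hidden in 16. The target falls into a three-ring carbonyl piece and a one-ring nucleophile. The demand is that addition is faster than enolisation toward Cβ. For that reason Cα is kept at the aldehyde level and not at the ketone level that direct opening of 15 would give, where Cβ–H would be acidic.

16 back to 15. No skeletal bond is cut; Cα is raised to the lactone oxidation level, because 15 is what the annulation makes. The demand is that reduction stops at the hemiacetal and uses no basic reagent.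

15 back to 13 and 14 (13 from 11, 14 from 12). The Cγ–Cβ and O7–Cα bonds, which close the lactone ring, are cut. This removes both chain stereocentres, one ring and a two-carbon unit at once and leaves a flat methide and a two-carbon acid chloride. The demand is that the catalyst chooses the enolate face (Cβ) and that the approach is endo (ring B' cis to the Cβ oxygen). 13 must also exist before 12 meets the phenoxide, so that O-acylation cannot compete.

13 back to 11 and 11 back to 10. The Cγ–S bond is cut, then sulfur is exchanged for hydroxyl. 13 cannot be stored; a sulfinate is expelled by mild base, a hydroxyl is not. The demand is that the exchange runs under acid weak enough to spare C2–O1.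

10 back to 7 and 9 (9 from 8). The Cγ–C1' bond of ring B' is cut. Cγ is then an aldehyde carbon already fixed on C8 and ring B' a simple arylmagnesium reagent. The demand is one extra equivalent of 9, because the C7 hydroxyl is free.

7 back to 6. The O7–benzyl bond is restored. Of the five benzyl ethers only the one on O7 has a carbonyl group beside it, so chelation singles it out. Doing this on the aldehyde saves the oxidation and the reduction that a diaryl ketone would need. The demand is that bromide attacks the primary benzyl carbon on O7 and not the secondary benzylic C2 on O1.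

6 back to 4 (through 5) and 4 back to 3. The C8–CHO bond, then the C8–Br bond, are cut. Bromination tells C8 from C6 and halogen–metal exchange turns that choice into a carbon–carbon bond. The demand is that no acidic proton remains, hence the 3-O-benzyl group.

3 back to 2 and 2 back to 1. Five O–benzyl bonds are cut. 1 brings rings A, B and C and the C2/C3 pair from the chiral pool. The demand is conditions that do not epimerise C2.

## Other disconnections considered

Alternative 1: The cut goes through ring A itself (C7–C8, C8a–C4a and C6–C7), so that C8 and C8a come from an alkyne and C4a to C7 from a four-carbon ketene source.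
- Forward step: the triisopropylsiloxyalkyne A2, which carries ring A', ring B' and the finished Cγ/Cβ diad, would be heated with 3-(benzyloxy)cyclobut-2-en-1-one A3. Electrocyclic opening to a vinylketene, [2+2] addition to the ynol ether, a second four-electron opening and six-electron closure should give phenol A1 (O7–H free, O1 silylated, O5 benzylated, chain on C8).
- In its favour: the three ring A oxygens emerge differentiated and the chain is on C8 by construction, so neither a regioselective bromination nor a chelation-controlled debenzylation is needed. On this point the alternative is better than the chosen plan. The cascade is neutral and thermal, with no ionic centre near the diad.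
- Against it: the step creates no stereocentre, so the diad must be made beforehand on an open chain by separate asymmetric chemistry. Its Cγ–H in A2 is benzylic and propargylic and exposed to propargyl–allene isomerisation on prolonged heating. After A1 all of ring C and ring B must still be attached at C4a (which has to be told from C6) and C2/C3 must be created.
- Comparison: structurally it solves ring A elegantly and leaves everything else, whereas the chosen plan takes rings A, B, C and C2/C3 from 1. Mechanistically a pericyclic cascade replaces a polar annulation. In step count it is clearly longer.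

Alternative 2: The cut removes Cα–Cβ and Cγ–C1' (ring B') together and leaves three pieces: Z-iodoalkene A5 (C8–CγH=CβH–I on the protected catechin, one olefination from 6), the ring A' benzylboronic ester A6 and the ring B' triflate A7.
- Forward step: iodine–lithium exchange of A5 and addition to A6 would give an alkenylboron ate complex. Pd(OAc)2 with a chiral MandyPhos-type bisphosphine and A7 should then shift the benzyl group from boron to Cβ while the aryl group is delivered to Cγ, giving boronate A4, which is oxidised with retention to the Cβ alcohol.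
- In its favour: the shift is anti to palladium and the reductive elimination is retentive, so a Z alkene must give the required relative configuration. The chosen plan has no such geometric guarantee for cis; here the alternative is better. Cβ arrives as a C–B bond, so no carbonyl group and no cation stand next to the diad afterwards, and the route is about four steps shorter. On step economy and endgame safety it is also better.
- Against it: alkenyl ate complexes substituted at the carbon remote from boron tend to transfer the alkenyl group directly (plain Suzuki–Miyaura coupling). Pinacol is the least helpful ligand on boron in that respect. The migrating group is a di-ortho-substituted benzyl, and the alkene carbon that must bind palladium carries the di-ortho-substituted ring A.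
- Comparison: the key step would stand at the edge of what this reaction class has shown, with three hindered partners at once. The chosen annulation stays inside a known reaction class and leaves one open question (cis or trans). In both plans the ligand or catalyst must overrule the distant C2/C3 centres, so on absolute control they are equal.

Alternative 3: The cut opens ring C at O1–C2 and removes the C3 oxygen, leading back to E-alkene A9 (O1 as tert-butyldimethylsilyl ether, C4a–CH2–CH=CH–ring B), which already holds the complete chain on C8.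
- Forward step: epoxidation with a fructose-derived ketone and KHSO5 (the ketone enantiomer that gives the 2S,3S epoxide A10), then fluoride and mild acid in the same flask. The freed O1 phenoxide should open A10 at benzylic C2 with inversion (6-endo-tet) to give A8 with the 2R,3S trans arrangement.
- In its favour: E geometry plus inversion gives the 2,3-trans relation stereospecifically and the reagent chooses the absolute sense, so enantiomeric flavan units would be reachable from one intermediate. In flexibility it is better than a chiral-pool start; in reliability of the trans relation it is equal.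
- Against it: A10 is a p-alkoxystyrene oxide and ionises easily, so opening may drift from SN2 to SN1 and lose the inversion. KHSO5 is an oxidant in the presence of electron-rich aryl ethers, 5-exo attack at C3 competes, and the ketone must overrule the two chain stereocentres.
- Comparison: the step does not touch the real problem. A9 must already hold the Cγ/Cβ diad on a hexasubstituted ring A assembled from small pieces with O1 and O7 differentiated, whereas 1 delivers ring A, ring C and C2/C3 ready-made. In step count it is much longer.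

Key step: step 8

## Route

Step 1
Reactants: 1 (+)-catechin, (2R,3S)-2-(3,4-dihydroxyphenyl)chromane-3,5,7-triol
Product: 2 (2R,3S)-5,7,3',4'-tetra-O-benzylcatechin
Conditions: BnBr (4.4 equiv), K2CO3, DMF, 0 °C → rt
Reagents that add atoms: benzyl bromide, BrCc1ccccc1
Why: Williamson etherification; K2CO3 deprotonates only the four phenols, so the secondary 3-OH stays free and C2/C3 are untouched.

Step 2
Reactants: 2 (2R,3S)-5,7,3',4'-tetra-O-benzylcatechin
Product: 3 (2R,3S)-3,5,7,3',4'-penta-O-benzylcatechin
Conditions: NaH, BnBr, n-Bu4NI (cat.), DMF, 0 °C → rt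
Reagents that add atoms: benzyl bromide, BrCc1ccccc1
Why: Williamson etherification of the secondary alkoxide; with all phenols capped the flavan cannot ring-open under base, so C2 does not epimerise. The 3-O-benzyl group removes the last acidic proton before the organolithium step.

Step 3
Reactants: 3 (2R,3S)-3,5,7,3',4'-penta-O-benzylcatechin
Product: 4 8-bromo-3,5,7,3',4'-penta-O-benzylcatechin
Conditions: NBS (1.0 equiv), CH2Cl2, −78 → 0 °C
Reagents that add atoms: N-bromosuccinimide, O=C1CCC(=O)N1Br
Why: Electrophilic aromatic bromination; in per-O-alkylated catechins C8 is the more nucleophilic of the two free ring A positions, and one equivalent at low temperature is known to give the 8-bromide.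

Step 4
Reactants: 4 8-bromo-3,5,7,3',4'-penta-O-benzylcatechin
Product: 6 8-formyl-3,5,7,3',4'-penta-O-benzylcatechin, via 8-lithio-3,5,7,3',4'-penta-O-benzylcatechin 5 (not isolated)
Conditions: n-BuLi, THF, −78 °C; DMF; H2O
Reagents that add atoms: N,N-dimethylformamide, CN(C)C=O
Why: Bromine–lithium exchange at −78 °C is faster than benzylic deprotonation, and formylation of the aryllithium with DMF places the future Cγ carbon on C8 with no C6 isomer.

Step 5
Reactants: 6 8-formyl-3,5,7,3',4'-penta-O-benzylcatechin
Product: 7 8-formyl-7-hydroxy-3,5,3',4'-tetra-O-benzylcatechin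
Conditions: MgBr2·OEt2 (3 equiv), PhMe–Et2O, rt → 50 °C
Reagents that add atoms: none
Why: Chelation-controlled ether cleavage: Mg2+ bridges the aldehyde oxygen and O7, and bromide removes the primary benzyl group by SN2 as benzyl bromide. O1 can chelate too, but its alkyl carbon is the secondary ring carbon C2 and reacts far more slowly; the other benzyl ethers have no neighbouring carbonyl group.

Step 6
Reactants: 7 8-formyl-7-hydroxy-3,5,3',4'-tetra-O-benzylcatechin; 8 4-bromo-1,2-bis(benzyloxy)benzene
Product: 10 7-hydroxy-8-{[3,4-bis(benzyloxy)phenyl](hydroxy)methyl}-3,5,3',4'-tetra-O-benzylcatechin (both carbinol epimers), via 3,4-bis(benzyloxy)phenylmagnesium bromide 9 (not isolated)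
Conditions: 8, Mg, THF, rt (2.5 equiv of 9); then 7, 0 °C → rt; neutral aqueous work-up
Reagents that add atoms: none
Why: Grignard formation and 1,2-addition to a salicylaldehyde: the first equivalent forms the magnesium phenoxide, the second adds to the aldehyde and makes the C1'(ring B')–Cγ bond. The new carbinol centre is not controlled and need not be, since it becomes trigonal in 13.

Step 7
Reactants: 10 7-hydroxy-8-{[3,4-bis(benzyloxy)phenyl](hydroxy)methyl}-3,5,3',4'-tetra-O-benzylcatechin
Product: 11 7-hydroxy-8-{[3,4-bis(benzyloxy)phenyl](p-tolylsulfonyl)methyl}-3,5,3',4'-tetra-O-benzylcatechin (both epimers at the sulfonyl carbon)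
Conditions: p-TolSO2H (2 equiv), CH2Cl2, 0 °C → rt
Reagents that add atoms: p-toluenesulfinic acid, Cc1ccc(cc1)S(=O)O
Why: SN1-type substitution: the weak acid ionises the electron-rich o-hydroxybenzhydrol to the protonated o-quinone methide and sulfinate adds through sulfur, giving a neutral, storable sulfone. An excess of the soft sulfur nucleophile should outcompete Friedel–Crafts attack by a second ring A.

Step 8
Reactants: 11 7-hydroxy-8-{[3,4-bis(benzyloxy)phenyl](p-tolylsulfonyl)methyl}-3,5,3',4'-tetra-O-benzylcatechin; 12 benzyloxyacetyl chloride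
Product: 15 (3R,4R)-cis-3-benzyloxy-4-[3,4-bis(benzyloxy)phenyl]-3,4-dihydrocoumarin annulated on O7/C8 of (2R,3S)-3,5,3',4'-tetra-O-benzylcatechin, via o-quinone methide 13 (not isolated), via benzyloxyketene 14 (not isolated)
Conditions: Cs2CO3 (1.2 equiv), PhMe–THF, 0 °C; then benzoylquinine (10–20 mol %), i-Pr2NEt (2.5 equiv), 12 (2 equiv, added over 3 h), −78 → −40 °C; cold aq. citric acid
Reagents that add atoms: none
Why: Cs2CO3 deprotonates the C7 phenol of 11 and p-toluenesulfinate leaves by 1,4-elimination, giving 13 (O=C7–C8=Cγ), a persistent methide because O5, O1 and ring B' stabilise its dipolar form, and one that is electrophilic only at Cγ. i-Pr2NEt then converts 12 into 14, which benzoylquinine captures through its quinuclidine nitrogen as the Z acylammonium enolate (benzyloxy cis to the enolate oxygen). The enolate carbon adds to Cγ (Cγ–Cβ bond) and the C7 phenoxide so formed attacks the acylammonium carbon (O7–Cα bond), closing the lactone ring by 6-exo-trig acyl substitution and releasing the catalyst. The closest known reaction type is the amine-catalysed formal [4+2] annulation of ketene enolates with o-quinone methides to 3,4-dihydrocoumarins. Cβ is controlled by the catalyst: its quinoline and benzoate groups cover one face of the enolate, so Cγ bonds to the open face, which is expected to give 3R. Cγ is controlled relative to Cβ by the endo approach of the E methide (ring B' on the C8a side), in which both enolate oxygens lie under the heterodiene and the bulky ammonium group points away; this places benzyloxy and ring B' cis (4R). The step needs reaction at O7/C8 only, which the substrate secures because the sulfonylmethyl group sits on C8 next to the single free phenol; it needs C–C bond formation before any O-acylation, which forming 13 first and adding 12 slowly at −78 °C secures; and it needs catalyst control over the C2/C3 centres, which are separated from Cγ by ring A and should exert little bias. A cold, weakly acidic quench keeps the amine bases from epimerising Cβ of the cis lactone.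

Step 9
Reactants: 15 (3R,4R)-cis-3-benzyloxy-4-[3,4-bis(benzyloxy)phenyl]-3,4-dihydrocoumarin annulated on O7/C8 of (2R,3S)-3,5,3',4'-tetra-O-benzylcatechin
Product: 16 (2RS,3R,4R)-3-benzyloxy-4-[3,4-bis(benzyloxy)phenyl]chroman-2-ol annulated on O7/C8 of (2R,3S)-3,5,3',4'-tetra-O-benzylcatechin (lactol of 15)
Conditions: i-Bu2AlH (1.1 equiv), CH2Cl2, −78 °C; aqueous work-up
Reagents that add atoms: none
Why: Partial reduction of an aryl lactone to the lactol; the tetrahedral aluminium alkoxide is stable at −78 °C and collapses only on work-up, and the non-basic hydride leaves the acidic Cβ–H alone. The hemiacetal carbon is the future Cα and its configuration is immaterial.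

Step 10
Reactants: 17 1,3,5-tris(benzyloxy)benzene
Product: 18 2-bromo-1,3,5-tris(benzyloxy)benzene
Conditions: NBS (1.0 equiv), CH2Cl2, −78 → 0 °C
Reagents that add atoms: N-bromosuccinimide, O=C1CCC(=O)N1Br
Why: Electrophilic aromatic bromination; the three free positions are equivalent, so only the stoichiometry has to be controlled.

Step 11
Reactants: 16 (2RS,3R,4R)-3-benzyloxy-4-[3,4-bis(benzyloxy)phenyl]chroman-2-ol annulated on O7/C8 of (2R,3S)-3,5,3',4'-tetra-O-benzylcatechin; 18 2-bromo-1,3,5-tris(benzyloxy)benzene
Product: 21 (1RS,2R,3R)-2-benzyloxy-3-[3,4-bis(benzyloxy)phenyl]-3-[(2R,3S)-3,5,3',4'-tetra-O-benzyl-7-hydroxycatechin-8-yl]-1-[2,4,6-tris(benzyloxy)phenyl]propan-1-ol, via 2,4,6-tris(benzyloxy)phenyllithium 19 (not isolated), via ring-opened lithium phenoxide aldehyde 20 (not isolated)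
Conditions: 18, n-BuLi, THF, −78 °C (3 equiv of 19); then 16, −78 → −30 °C; neutral aqueous work-up
Reagents that add atoms: none
Why: Bromine–lithium exchange, then addition of an aryllithium to a lactol: the first equivalent deprotonates 16, which opens to 20, and the next adds to the aldehyde faster than it enolises it, forming the Cα–C1(ring A') bond. Cα never passes through a ketone, so Cβ cannot epimerise by enolisation or by ketene formation from the aryl ester. The new Cα carbinol centre is uncontrolled and is removed in step 12.

Step 12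
Reactants: 21 (1RS,2R,3R)-2-benzyloxy-3-[3,4-bis(benzyloxy)phenyl]-3-[(2R,3S)-3,5,3',4'-tetra-O-benzyl-7-hydroxycatechin-8-yl]-1-[2,4,6-tris(benzyloxy)phenyl]propan-1-ol
Product: 22 8-{(1R,2S)-2-benzyloxy-1-[3,4-bis(benzyloxy)phenyl]-3-[2,4,6-tris(benzyloxy)phenyl]propyl}-7-hydroxy-3,5,3',4'-tetra-O-benzylcatechin
Conditions: Et3SiH (10 equiv), CF3CO2H (5 equiv), CH2Cl2, −78 → −30 °C
Reagents that add atoms: none
Why: Ionic hydrogenation: the 2,4,6-trialkoxybenzylic alcohol ionises under mild acid at low temperature and the cation takes hydride from the silane present in large excess. Capture of the cation by the C7 hydroxyl would give a cyclic benzylic ether that re-ionises under the same conditions, so it only stores the cation; Cβ and Cγ are not involved.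

Step 13
Reactants: 22 8-{(1R,2S)-2-benzyloxy-1-[3,4-bis(benzyloxy)phenyl]-3-[2,4,6-tris(benzyloxy)phenyl]propyl}-7-hydroxy-3,5,3',4'-tetra-O-benzylcatechin
Product: 23 gambiriin A1
Conditions: H2 (1 atm), Pd(OH)2/C, THF–MeOH, rt
Reagents that add atoms: none
Why: Hydrogenolysis of ten benzyl ethers over Pd(OH)2/C under neutral conditions, the standard last step for benzyl-protected flavan-3-ol oligomers. The C2–O1 ring ether and the carbon–carbon bonds at Cγ are not cleaved under these conditions and no stereocentre is touched.

## Compound list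

1 | (+)-catechin, (2R,3S)-2-(3,4-dihydroxyphenyl)chromane-3,5,7-triol | Oc1cc(O)c2c(c1)O[C@H](c1ccc(O)c(O)c1)[C@@H](O)C2 | starting material

2 | (2R,3S)-5,7,3',4'-tetra-O-benzylcatechin | c1ccccc1COc1cc(OCc3ccccc3)c2c(c1)O[C@H](c1ccc(OCc3ccccc3)c(OCc3ccccc3)c1)[C@@H](O)C2 | intermediate

3 | (2R,3S)-3,5,7,3',4'-penta-O-benzylcatechin | c1ccccc1COc1cc(OCc3ccccc3)c2c(c1)O[C@H](c1ccc(OCc3ccccc3)c(OCc3ccccc3)c1)[C@@H](OCc3ccccc3)C2 | intermediate

4 | 8-bromo-3,5,7,3',4'-penta-O-benzylcatechin (2R,3S) | Brc1c(OCc3ccccc3)cc(OCc3ccccc3)c2c1O[C@H](c1ccc(OCc3ccccc3)c(OCc3ccccc3)c1)[C@@H](OCc3ccccc3)C2 | intermediate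

5 | 8-lithio-3,5,7,3',4'-penta-O-benzylcatechin (2R,3S) | [Li]c1c(OCc3ccccc3)cc(OCc3ccccc3)c2c1O[C@H](c1ccc(OCc3ccccc3)c(OCc3ccccc3)c1)[C@@H](OCc3ccccc3)C2 | intermediate

6 | 8-formyl-3,5,7,3',4'-penta-O-benzylcatechin (2R,3S) | O=Cc1c(OCc3ccccc3)cc(OCc3ccccc3)c2c1O[C@H](c1ccc(OCc3ccccc3)c(OCc3ccccc3)c1)[C@@H](OCc3ccccc3)C2 | intermediate

7 | 8-formyl-7-hydroxy-3,5,3',4'-tetra-O-benzylcatechin (2R,3S) | O=Cc1c(O)cc(OCc3ccccc3)c2c1O[C@H](c1ccc(OCc3ccccc3)c(OCc3ccccc3)c1)[C@@H](OCc3ccccc3)C2 | intermediate

8 | 4-bromo-1,2-bis(benzyloxy)benzene | Brc1ccc(OCc2ccccc2)c(OCc2ccccc2)c1 | starting material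

9 | 3,4-bis(benzyloxy)phenylmagnesium bromide | Br[Mg]c1ccc(OCc2ccccc2)c(OCc2ccccc2)c1 | intermediate

10 | 7-hydroxy-8-{[3,4-bis(benzyloxy)phenyl](hydroxy)methyl}-3,5,3',4'-tetra-O-benzylcatechin (2R,3S; both carbinol epimers) | OC(c1ccc(OCc3ccccc3)c(OCc3ccccc3)c1)c1c(O)cc(OCc3ccccc3)c2c1O[C@H](c1ccc(OCc3ccccc3)c(OCc3ccccc3)c1)[C@@H](OCc3ccccc3)C2 | intermediate

11 | 7-hydroxy-8-{[3,4-bis(benzyloxy)phenyl](p-tolylsulfonyl)methyl}-3,5,3',4'-tetra-O-benzylcatechin (2R,3S; both epimers at the sulfonyl carbon) | Cc1ccc(cc1)S(=O)(=O)C(c1ccc(OCc3ccccc3)c(OCc3ccccc3)c1)c1c(O)cc(OCc3ccccc3)c2c1O[C@H](c1ccc(OCc3ccccc3)c(OCc3ccccc3)c1)[C@@H](OCc3ccccc3)C2 | intermediate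

12 | benzyloxyacetyl chloride | O=C(Cl)COCc1ccccc1 | starting material

13 | o-quinone methide of 11: 8-[3,4-bis(benzyloxy)benzylidene]-7-oxo form of (2R,3S)-3,5,3',4'-tetra-O-benzylcatechin (O=C7–C8=Cγ; geometry at C8=Cγ not fixed) | O=C1C=C(OCc3ccccc3)C2=C(O[C@H](c4ccc(OCc3ccccc3)c(OCc3ccccc3)c4)[C@@H](OCc3ccccc3)C2)C1=Cc1ccc(OCc3ccccc3)c(OCc3ccccc3)c1 | intermediate

14 | benzyloxyketene | O=C=COCc1ccccc1 | intermediate

15 | (3R,4R)-cis-3-benzyloxy-4-[3,4-bis(benzyloxy)phenyl]-3,4-dihydrocoumarin annulated on O7/C8 of (2R,3S)-3,5,3',4'-tetra-O-benzylcatechin (lactone O on C7, lactone C4 on C8) | O=C1[C@H](OCc3ccccc3)[C@H](c4ccc(OCc3ccccc3)c(OCc3ccccc3)c4)c2c(O1)cc(OCc3ccccc3)c5c2O[C@H](c2ccc(OCc3ccccc3)c(OCc3ccccc3)c2)[C@@H](OCc3ccccc3)C5 | intermediate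

16 | (2RS,3R,4R)-3-benzyloxy-4-[3,4-bis(benzyloxy)phenyl]chroman-2-ol annulated on O7/C8 of (2R,3S)-3,5,3',4'-tetra-O-benzylcatechin (lactol of 15) | OC1[C@H](OCc3ccccc3)[C@H](c4ccc(OCc3ccccc3)c(OCc3ccccc3)c4)c2c(O1)cc(OCc3ccccc3)c5c2O[C@H](c2ccc(OCc3ccccc3)c(OCc3ccccc3)c2)[C@@H](OCc3ccccc3)C5 | intermediate

17 | 1,3,5-tris(benzyloxy)benzene | c1ccccc1COc1cc(OCc2ccccc2)cc(OCc2ccccc2)c1 | starting material

18 | 2-bromo-1,3,5-tris(benzyloxy)benzene | Brc1c(OCc2ccccc2)cc(OCc2ccccc2)cc1OCc2ccccc2 | intermediate

19 | 2,4,6-tris(benzyloxy)phenyllithium | [Li]c1c(OCc2ccccc2)cc(OCc2ccccc2)cc1OCc2ccccc2 | intermediate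

20 | (2R,3R)-2-benzyloxy-3-[3,4-bis(benzyloxy)phenyl]-3-[(2R,3S)-3,5,3',4'-tetra-O-benzyl-7-(lithiooxy)catechin-8-yl]propanal | O=C[C@H](OCc3ccccc3)[C@H](c4ccc(OCc3ccccc3)c(OCc3ccccc3)c4)c2c(O[Li])cc(OCc3ccccc3)c5c2O[C@H](c2ccc(OCc3ccccc3)c(OCc3ccccc3)c2)[C@@H](OCc3ccccc3)C5 | intermediate

21 | (1RS,2R,3R)-2-benzyloxy-3-[3,4-bis(benzyloxy)phenyl]-3-[(2R,3S)-3,5,3',4'-tetra-O-benzyl-7-hydroxycatechin-8-yl]-1-[2,4,6-tris(benzyloxy)phenyl]propan-1-ol | OC(c1c(OCc3ccccc3)cc(OCc3ccccc3)cc1OCc3ccccc3)[C@H](OCc3ccccc3)[C@H](c4ccc(OCc3ccccc3)c(OCc3ccccc3)c4)c2c(O)cc(OCc3ccccc3)c5c2O[C@H](c2ccc(OCc3ccccc3)c(OCc3ccccc3)c2)[C@@H](OCc3ccccc3)C5 | intermediate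

22 | 8-{(1R,2S)-2-benzyloxy-1-[3,4-bis(benzyloxy)phenyl]-3-[2,4,6-tris(benzyloxy)phenyl]propyl}-7-hydroxy-3,5,3',4'-tetra-O-benzylcatechin (2R,3S) | C(c1c(OCc3ccccc3)cc(OCc3ccccc3)cc1OCc3ccccc3)[C@H](OCc3ccccc3)[C@H](c4ccc(OCc3ccccc3)c(OCc3ccccc3)c4)c2c(O)cc(OCc3ccccc3)c5c2O[C@H](c2ccc(OCc3ccccc3)c(OCc3ccccc3)c2)[C@@H](OCc3ccccc3)C5 | intermediate

23 | gambiriin A1, 8-[(1R,2S)-1-(3,4-dihydroxyphenyl)-2-hydroxy-3-(2,4,6-trihydroxyphenyl)propyl]-(+)-catechin | Oc1cc(O)c(C[C@H](O)[C@H](c2ccc(O)c(O)c2)c2c(O)cc(O)c3c2O[C@H](c2ccc(O)c(O)c2)[C@@H](O)C3)c(O)c1 | target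

## Step count and uncertain steps

Total: 13 steps. Longest linear sequence: 12 steps (steps 1 to 9, 11, 12 and 13, from 1). Step 10 is a one-step branch.

Step 8 (key step).
- The conjugate addition may pass through an open or exo arrangement and give the trans lactone, because the methide can react through either C8=Cγ geometry (ring B' has an oxygen-bearing carbon on both sides).
- Facial selection by the catalyst may be weak or of the opposite sense.
- The electron-rich methide may react so slowly that the ketene dimerises, or unreacted phenoxide is O-acylated.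
- The amine bases may epimerise Cβ of the product.
- Fallback, from 11 back to 15: stoichiometric control by an auxiliary. The sodium enolate (NaN(SiMe3)2, THF, −78 °C) of (S)-4-benzyl-3-(benzyloxyacetyl)oxazolidin-2-one F1, made from (S)-4-benzyloxazolidin-2-one and 12, would be added to 13 generated from 11 as in step 8. Conjugate addition of the chelated Z enolate on the face away from the benzyl group gives the open-chain imide (2R,3R)-2-benzyloxy-3-[3,4-bis(benzyloxy)phenyl]-3-(7-hydroxy-tetra-O-benzylcatechin-8-yl)propanoyl oxazolidinone F2, with Cβ fixed by the auxiliary. Warming with i-Pr2NEt and 4-dimethylaminopyridine lets the C7 phenoxide displace the oxazolidinone and close 15. Only the Cγ epimers, if both form, would then need separation.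

Step 12.
- The Cα cation may lose the Cβ proton to an enol ether, whose reprotonation scrambles Cβ.
- Friedel–Crafts ring closure onto ring B' may give an indane.
- The acid may ionise the C2–O1 bond.
- Fallback, from 21 directly to 23: hydrogenolysis over Pd(OH)2/C in THF–MeOH with acetic acid. The C–OH bond of the electron-rich benzylic alcohol is cleaved on the metal surface together with the benzyl ethers, without a free cation; no new compound is made (F0).

Step 11.
- Addition of the di-ortho-substituted aryllithium to the hindered aldehyde may be slow, so enolisation of 20 (epimerisation at Cβ) competes.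
- Retro-conjugate addition from the phenoxide of 20 (loss of the Cγ–Cβ bond) is possible.
- The lactolate may open incompletely.
- Fallback, from 16 and 17 back to 22: electrophilic instead of anionic arylation. BF3·OEt2 (CH2Cl2, −40 °C) would ionise 16 to its cyclic oxocarbenium ion, which 17 attacks in a Friedel–Crafts reaction to give the 2-[2,4,6-tris(benzyloxy)phenyl]chromane F3. Et3SiH and CF3CO2H then cleave its O7–Cα benzylic ether reductively through the same cation as in step 12 and deliver 22.

Step 7.
- The sulfone of so electron-rich a benzhydryl system may lose sulfinate on silica or in solution.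
- The benzhydryl cation may alkylate C6 of a second molecule (oligomerisation) before sulfinate captures it.
- Fallback, from 7 to 13 without a sulfone: 7 is converted into its tert-butyl carbonate, 7-O-(tert-butoxycarbonyl)-8-formyl-3,5,3',4'-tetra-O-benzylcatechin F4 (Boc2O, i-Pr2NEt, cat. 4-dimethylaminopyridine). Addition of 9 (1.05 equiv, THF, −78 °C) gives a magnesium alkoxide that takes over the carbonate group from O7. On warming to about −40 °C the liberated phenoxide expels tert-butyl carbonate and forms 13, which is used at once as in step 8.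

Step 9.
- The aluminate may collapse in the flask, because aryloxide is a good leaving group, and the aldehyde is then over-reduced to the diol.
- Fallback, from 15 back to 21: the organocerium reagent from 19 and CeCl3 (THF, −78 °C), which is nucleophilic but weakly basic, adds once to the lactone carbonyl and gives the hydroxy ketone (2R,3R)-2-benzyloxy-3-[3,4-bis(benzyloxy)phenyl]-3-(7-hydroxy-tetra-O-benzylcatechin-8-yl)-1-[2,4,6-tris(benzyloxy)phenyl]propan-1-one F5. NaBH4 (MeOH–THF, −20 °C) reduces it to 21.

## Further compounds

F1 | step 8 | (S)-4-benzyl-3-(benzyloxyacetyl)oxazolidin-2-one | O=C(COCc1ccccc1)N1[C@@H](Cc2ccccc2)COC1=O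

F2 | step 8 | (S)-4-benzyl-3-{(2R,3R)-2-benzyloxy-3-[3,4-bis(benzyloxy)phenyl]-3-[(2R,3S)-3,5,3',4'-tetra-O-benzyl-7-hydroxycatechin-8-yl]propanoyl}oxazolidin-2-one | O=C([C@H](OCc3ccccc3)[C@H](c4ccc(OCc3ccccc3)c(OCc3ccccc3)c4)c2c(O)cc(OCc3ccccc3)c5c2O[C@H](c2ccc(OCc3ccccc3)c(OCc3ccccc3)c2)[C@@H](OCc3ccccc3)C5)N1[C@@H](Cc2ccccc2)COC1=O

F0 | step 12 | none | none

F3 | step 11 | (2RS,3R,4R)-3-benzyloxy-4-[3,4-bis(benzyloxy)phenyl]-2-[2,4,6-tris(benzyloxy)phenyl]chromane annulated on O7/C8 of (2R,3S)-3,5,3',4'-tetra-O-benzylcatechin | C1(c6c(OCc3ccccc3)cc(OCc3ccccc3)cc6OCc3ccccc3)[C@H](OCc3ccccc3)[C@H](c4ccc(OCc3ccccc3)c(OCc3ccccc3)c4)c2c(O1)cc(OCc3ccccc3)c5c2O[C@H](c2ccc(OCc3ccccc3)c(OCc3ccccc3)c2)[C@@H](OCc3ccccc3)C5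

F4 | step 7 | 7-O-(tert-butoxycarbonyl)-8-formyl-3,5,3',4'-tetra-O-benzylcatechin (2R,3S) | O=Cc1c(OC(=O)OC(C)(C)C)cc(OCc3ccccc3)c2c1O[C@H](c1ccc(OCc3ccccc3)c(OCc3ccccc3)c1)[C@@H](OCc3ccccc3)C2

F5 | step 9 | (2R,3R)-2-benzyloxy-3-[3,4-bis(benzyloxy)phenyl]-3-[(2R,3S)-3,5,3',4'-tetra-O-benzyl-7-hydroxycatechin-8-yl]-1-[2,4,6-tris(benzyloxy)phenyl]propan-1-one | O=C(c1c(OCc3ccccc3)cc(OCc3ccccc3)cc1OCc3ccccc3)[C@H](OCc3ccccc3)[C@H](c4ccc(OCc3ccccc3)c(OCc3ccccc3)c4)c2c(O)cc(OCc3ccccc3)c5c2O[C@H](c2ccc(OCc3ccccc3)c(OCc3ccccc3)c2)[C@@H](OCc3ccccc3)C5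

A1 | alternative 1 | ring A phenol from the benzannulation (O7–H free, O1 triisopropylsilyl, O5 benzyl, protected chain on C8) | c9ccccc9COc1cc(OCc9ccccc9)c(C[C@H](OCc9ccccc9)[C@H](c2ccc(OCc9ccccc9)c(OCc9ccccc9)c2)c2c(O)cc(OCc9ccccc9)cc2O[Si](C(C)C)(C(C)C)C(C)C)c(OCc9ccccc9)c1

A2 | alternative 1 | triisopropylsiloxyalkyne carrying the protected Cγ/Cβ diad, ring B' and ring A' | CC(C)[Si](C(C)C)(C(C)C)OC#C[C@@H](c1ccc(OCc2ccccc2)c(OCc2ccccc2)c1)[C@@H](OCc2ccccc2)Cc1c(OCc2ccccc2)cc(OCc2ccccc2)cc1OCc2ccccc2

A3 | alternative 1 | 3-(benzyloxy)cyclobut-2-en-1-one | O=C1C=C(OCc2ccccc2)C1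

A4 | alternative 2 | fully benzylated target skeleton with a pinacol boronate at Cβ | c9ccccc9COc1cc(OCc9ccccc9)c(C[C@H](B4OC(C)(C)C(C)(C)O4)[C@H](c2ccc(OCc9ccccc9)c(OCc9ccccc9)c2)c2c(OCc9ccccc9)cc(OCc9ccccc9)c3c2O[C@H](c2ccc(OCc9ccccc9)c(OCc9ccccc9)c2)[C@@H](OCc9ccccc9)C3)c(OCc9ccccc9)c1

A5 | alternative 2 | 8-[(Z)-2-iodoethenyl]-3,5,7,3',4'-penta-O-benzylcatechin (2R,3S) | I/C=C\c1c(OCc3ccccc3)cc(OCc3ccccc3)c2c1O[C@H](c1ccc(OCc3ccccc3)c(OCc3ccccc3)c1)[C@@H](OCc3ccccc3)C2

A6 | alternative 2 | 2-[2,4,6-tris(benzyloxy)benzyl]-4,4,5,5-tetramethyl-1,3,2-dioxaborolane | CC1(C)OB(Cc2c(OCc3ccccc3)cc(OCc3ccccc3)cc2OCc3ccccc3)OC1(C)C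

A7 | alternative 2 | 3,4-bis(benzyloxy)phenyl trifluoromethanesulfonate | O=S(=O)(Oc1ccc(OCc2ccccc2)c(OCc2ccccc2)c1)C(F)(F)F

A8 | alternative 3 | deca-O-benzyl target with free C3 hydroxyl | c9ccccc9COc1cc(OCc9ccccc9)c(C[C@H](OCc9ccccc9)[C@H](c2ccc(OCc9ccccc9)c(OCc9ccccc9)c2)c2c(OCc9ccccc9)cc(OCc9ccccc9)c3c2O[C@H](c2ccc(OCc9ccccc9)c(OCc9ccccc9)c2)[C@@H](O)C3)c(OCc9ccccc9)c1

A9 | alternative 3 | E-alkene with O1 as tert-butyldimethylsilyl ether and the protected chain on C8 | c9ccccc9COc1cc(OCc9ccccc9)c(C[C@H](OCc9ccccc9)[C@H](c2ccc(OCc9ccccc9)c(OCc9ccccc9)c2)c2c(OCc9ccccc9)cc(OCc9ccccc9)c(C/C=C/c3ccc(OCc9ccccc9)c(OCc9ccccc9)c3)c2O[Si](C)(C)C(C)(C)C)c(OCc9ccccc9)c1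

A10 | alternative 3 | (2S,3S)-trans-epoxide of the E-alkene | c9ccccc9COc1cc(OCc9ccccc9)c(C[C@H](OCc9ccccc9)[C@H](c2ccc(OCc9ccccc9)c(OCc9ccccc9)c2)c2c(OCc9ccccc9)cc(OCc9ccccc9)c(C[C@@H]4O[C@H]4c3ccc(OCc9ccccc9)c(OCc9ccccc9)c3)c2O[Si](C)(C)C(C)(C)C)c(OCc9ccccc9)c1
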